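**Plan**
1. Hardest feature: ring B of the naphthalene carries the ester carbonyl at C2 and a catechol ring at C4, with C3 free. No simple naphthalene offers this 1,3-pattern, and it sits on a base-sensitive α-acyloxy acid among three catechols.
2. Enabling feature: ring A (C4a–C8a with the C6/C7 oxygens), C1, C2, the ester C=O and the whole (R)-3-(3,4-dihydroxyphenyl)lactate together are an intact rosmarinic acid. Only C3, C4 and the pendant catechol (a C6–C2 unit) are missing, and C4a lies para to the C7 oxygen. Target = rosmarinic acid + ArCOCH2Br − HBr − H2O, which is redox-neutral.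
3. Cuts: C2–C3 (caffeoyl C8–C8′) and C4–C4a (caffeoyl C6–C7′). These are the two bonds of the presumed biosynthesis (8–8′ coupling, 6–7′ closure, C9′ lost). The depside ester bond is never cut.
4. Forward: rosmarinic acid is perbenzylated. Radical C8–H phenacylation makes C2–C3, and acid cyclodehydration in the same flask makes C4–C4a and aromatises ring B, the only ring formed. One hydrogenolysis then frees six phenols and the acid.
5. Stereochemistry: the single (R) centre comes with rosmarinic acid (chiral pool), and no step touches its bonds.

Key step: step 4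

Assumption: natural (R)-(+)-rosmarinic acid of high enantiomeric purity is taken as a commercial starting material; its centre has the configuration written in the target SMILES.

**Step 1**
Reactants: 1 (R)-rosmarinic acid
Product: 2 pentabenzyl rosmarinate, benzyl (2R)-3-[3,4-bis(benzyloxy)phenyl]-2-{[(E)-3-[3,4-bis(benzyloxy)phenyl]prop-2-enoyl]oxy}propanoate
Conditions: BnBr (6 equiv), K2CO3 (6 equiv), DMF, Ar, rt
Reagents that add atoms: benzyl bromide, BrCc1ccccc1
Why: Williamson etherification of the four phenoxides and SN2 alkylation of the carboxylate, the standard exhaustive alkylation of depsides; at room temperature under argon the aliphatic ester and the untouched (R) centre should survive the carbonate base.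

**Step 2**
Reactants: 3 3',4'-dihydroxyacetophenone
Product: 4 3',4'-bis(benzyloxy)acetophenone
Conditions: BnBr (2.3 equiv), K2CO3 (2.5 equiv), acetone, reflux
Reagents that add atoms: benzyl bromide, BrCc1ccccc1
Why: Williamson etherification of a catechol ketone, a routine reaction with no competing site.

**Step 3**
Reactants: 4 3',4'-bis(benzyloxy)acetophenone
Product: 5 2-bromo-3',4'-bis(benzyloxy)acetophenone
Conditions: CuBr2 (2 equiv), EtOAc/CHCl3 (1:1), reflux
Reagents that add atoms: copper(II) bromide, [Cu+2].[Br-].[Br-]
Why: Heterogeneous copper(II) bromide α-bromination of an aryl methyl ketone through its enol should stop at the monobromide, and the acyl group protects the ring from electrophilic bromination.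

**Step 4**
Reactants: 2 pentabenzyl rosmarinate; 5 2-bromo-3',4'-bis(benzyloxy)acetophenone
Product: 7 heptabenzyl eritrichin, benzyl (2R)-3-[3,4-bis(benzyloxy)phenyl]-2-({6,7-bis(benzyloxy)-4-[3,4-bis(benzyloxy)phenyl]-2-naphthoyl}oxy)propanoate, via C8-phenacyl rosmarinate [benzyl (2R)-3-[3,4-bis(benzyloxy)phenyl]-2-{[(2E)-2-[3,4-bis(benzyloxy)benzylidene]-4-[3,4-bis(benzyloxy)phenyl]-4-oxobutanoyl]oxy}propanoate] 6 (not isolated)
Conditions: 5 (1.5 equiv), fac-Ir(ppy)3 (1 mol %), 2,6-lutidine (1.5 equiv), degassed MeCN (0.05 M), 450 nm LEDs, rt; then evaporate, TFA/CH2Cl2 (1:4), rt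
Reagents that add atoms: none
Why: Proposed new method: excited fac-Ir(ppy)3 should reduce 5 to the electrophilic phenacyl radical, which adds to C8 of the caffeoyl alkene of 2 (largest HOMO coefficient, adduct is a 3,4-dialkoxybenzyl radical at C7); Ir(IV) or bromine-atom transfer from 5 turns this radical into the C7 cation, and loss of H8 to lutidine gives 6. The closest known reaction types are the photoredox Heck-type alkenylation of α-bromo ketones with styrenes, the Mn(III)- or Ce(IV)-mediated addition of 1,3-dicarbonyl radicals to the same α-carbon of cinnamic esters, and the radical decarboxylative alkylation of cinnamic acids; new are the simple phenacyl radical on a cinnamate ester with retention of the alkene and the link to ring closure. In TFA the protonated aryl ketone is attacked by caffeoyl C6 in a 6-exo-trig Friedel–Crafts hydroxyalkylation (Bradsher-type cyclodehydration), and loss of water from the doubly benzylic carbinol aromatises ring B, as in the classical acid conversion of α-benzylidene-β-aroylpropionic acids into 4-aryl-2-naphthoic acids. No stereocentre is formed; only the E isomer of 6 (aryl trans to the ester, cis to CH2COAr, the thermodynamic isomer) can close, and the Z isomer or any product of bromide or carbonyl-oxygen capture of the C7 cation should return to it under acid by ionisation or keto–dienol tautomerism, so that the irreversible aromatisation drains all of them. The step needs closure at C6 rather than C2, secured because C6 is para to the C3 benzyloxy group and unhindered while C2 is flanked on both sides, and it needs ketone activation rather than alkene protonation (which would let the aroyl ring close a tetralone), secured by the much higher basicity of the p-alkoxyaryl ketone and the deactivation of that ring by its acyl group. The lactate part has no alkene and its (R) centre is insulated from radical and cation, so it should pass unchanged.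

**Step 5**
Reactants: 7 heptabenzyl eritrichin
Product: 8 eritrichin
Conditions: H2 (1 atm), 10% Pd/C, THF/MeOH (1:1), rt; filtration and evaporation under Ar
Reagents that add atoms: none
Why: Catalytic hydrogenolysis cleaves the six aryl benzyl ethers and the benzyl ester in one operation; the target has no alkene, the naphthalene is not reduced at 1 atm, and the ester C–O at the stereocentre is homobenzylic and inert, so the (R) configuration is kept.

**Compound list**
1 | (R)-rosmarinic acid | O=C(O[C@H](Cc1ccc(O)c(O)c1)C(=O)O)/C=C/c1ccc(O)c(O)c1 | starting material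
2 | pentabenzyl rosmarinate | O=C(O[C@H](Cc1ccc(OCc2ccccc2)c(OCc2ccccc2)c1)C(=O)OCc1ccccc1)/C=C/c1ccc(OCc2ccccc2)c(OCc2ccccc2)c1 | intermediate
3 | 3',4'-dihydroxyacetophenone | CC(=O)c1ccc(O)c(O)c1 | starting material
4 | 3',4'-bis(benzyloxy)acetophenone | CC(=O)c1ccc(OCc2ccccc2)c(OCc2ccccc2)c1 | intermediate
5 | 2-bromo-3',4'-bis(benzyloxy)acetophenone | O=C(CBr)c1ccc(OCc2ccccc2)c(OCc2ccccc2)c1 | intermediate
6 | C8-phenacyl rosmarinate, (E)-α-arylidene-γ-keto ester (not isolated) | O=C(O[C@H](Cc1ccc(OCc2ccccc2)c(OCc2ccccc2)c1)C(=O)OCc1ccccc1)/C(CC(=O)c1ccc(OCc2ccccc2)c(OCc2ccccc2)c1)=C/c1ccc(OCc2ccccc2)c(OCc2ccccc2)c1 | intermediate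
7 | heptabenzyl eritrichin | O=C(O[C@H](Cc1ccc(OCc2ccccc2)c(OCc2ccccc2)c1)C(=O)OCc1ccccc1)c1cc(-c2ccc(OCc3ccccc3)c(OCc3ccccc3)c2)c2cc(OCc3ccccc3)c(OCc3ccccc3)cc2c1 | intermediate
8 | eritrichin | O=C(O[C@H](Cc1ccc(O)c(O)c1)C(=O)O)c1cc(-c2ccc(O)c(O)c2)c2cc(O)c(O)cc2c1 | target

**Total step count:** 5. **Longest linear sequence:** 4 (steps 2, 3, 4, 5).

**Steps most likely to fail**

**Step 4 (Proposed new method).**
- The phenacyl radical may add too slowly to the ester-bearing, 1,2-disubstituted alkene carbon. Hydrogen abstraction, sensitised E/Z isomerisation and [2+2] dimerisation of the cinnamate could then take over.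
- In the acid stage, premature loss of benzyl groups or closure by the wrong ring may erode the material.

The fallback uses known chemistry only. It sets out from 5 and comes back at 7.
- Alkylation of the sodium salt of commercial tert-butyl diethylphosphonoacetate (NaH, THF) with 5 should give tert-butyl 4-[3,4-bis(benzyloxy)phenyl]-2-(diethoxyphosphoryl)-4-oxobutanoate F1.
- Horner–Wadsworth–Emmons olefination of commercial 3,4-bis(benzyloxy)benzaldehyde with F1 should give tert-butyl (E)-2-[3,4-bis(benzyloxy)benzylidene]-4-[3,4-bis(benzyloxy)phenyl]-4-oxobutanoate F2.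
- TFA/CH2Cl2 cleaves the tert-butyl ester and cyclodehydrates to 6,7-bis(benzyloxy)-4-[3,4-bis(benzyloxy)phenyl]-2-naphthoic acid F3.
- Commercial sodium (R)-3-(3,4-dihydroxyphenyl)lactate is tribenzylated (BnBr, K2CO3, DMF) to benzyl (R)-3-[3,4-bis(benzyloxy)phenyl]-2-hydroxypropanoate F4.
- Steglich esterification of F3 with F4 (EDC, DMAP, CH2Cl2) gives 7.

**Step 5.** The sevenfold hydrogenolysis may stall when partly deprotected polyphenols precipitate on the catalyst, and the free catechols may autoxidise during work-up. The fallback sets out from 7 and comes back at 8. It is a non-reductive Lewis-acid debenzylation with BCl3 and pentamethylbenzene as cation scavenger (CH2Cl2, −78 to 0 °C), followed by a methanol quench under argon. It proceeds by C–O ionisation instead of surface hydrogenolysis and makes no new compound (F0).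

**Step 3.** Over-bromination at the methyl group, ring bromination of the dialkoxyarene, or loss of benzyl groups to the acid released at reflux may occur. The fallback sets out from 4 and comes back at 5. Soft enolisation (TMSOTf, Et3N, CH2Cl2, 0 °C) gives 1-[3,4-bis(benzyloxy)phenyl]vinyl trimethylsilyl ether F5. This is brominated with NBS (THF, −78 to 0 °C) under neutral conditions at the only nucleophilic carbon.

**Further compounds**
F1 | step 4 | tert-butyl 4-[3,4-bis(benzyloxy)phenyl]-2-(diethoxyphosphoryl)-4-oxobutanoate (racemic) | CCOP(=O)(OCC)C(CC(=O)c1ccc(OCc2ccccc2)c(OCc2ccccc2)c1)C(=O)OC(C)(C)C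
F2 | step 4 | tert-butyl (E)-2-[3,4-bis(benzyloxy)benzylidene]-4-[3,4-bis(benzyloxy)phenyl]-4-oxobutanoate | CC(C)(C)OC(=O)/C(CC(=O)c1ccc(OCc2ccccc2)c(OCc2ccccc2)c1)=C/c1ccc(OCc2ccccc2)c(OCc2ccccc2)c1
F3 | step 4 | 6,7-bis(benzyloxy)-4-[3,4-bis(benzyloxy)phenyl]-2-naphthoic acid | OC(=O)c1cc(-c2ccc(OCc3ccccc3)c(OCc3ccccc3)c2)c2cc(OCc3ccccc3)c(OCc3ccccc3)cc2c1
F4 | step 4 | benzyl (R)-3-[3,4-bis(benzyloxy)phenyl]-2-hydroxypropanoate | O[C@H](Cc1ccc(OCc2ccccc2)c(OCc2ccccc2)c1)C(=O)OCc1ccccc1
F0 | step 5 | none | none
F5 | step 3 | 1-[3,4-bis(benzyloxy)phenyl]vinyl trimethylsilyl ether | C=C(O[Si](C)(C)C)c1ccc(OCc2ccccc2)c(OCc2ccccc2)c1
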